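The plan rests on cutting C2–C3 of ring A. The feature exploited is the 1,3-relation of the C1 and C3 oxygens in ring A, flanked by quaternary C10 and by C4 with its C15 methylene. In the 2,3-seco form (acetyl on C10, 1-formylvinyl on C5 of a finished ring B), C2 is the only enolisable carbon. One silyl-triflate-mediated Mukaiyama aldol therefore closes ring A, creates the C3 carbinol and leaves C4=C15 untouched. The precursor is an oxidised elemane. Esterification of geraniol and an enantioselective Ireland–Claisen rearrangement join all fifteen carbons (C5, C10). A carbonyl-ene reaction closes ring B (C6, C7), and SeO2 and Wacker oxidations add the carbonyls.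

Key step: step 11

Remark: eudesmane numbering is used for all intermediates, including the seco (elemane-type) ones. α/β refer to the usual drawing with the C10 methyl group β. "TBS-acryloyl" means 2-{[(tert-butyldimethylsilyl)oxy]methyl}acryloyl.
Assumption: the (R,R)-diazaborolidine is taken to give (2S,3S)-5; should the sense of induction be the opposite, its (S,S)-enantiomer is used instead.

Step 1
Reactants: 1 geraniol; 2 3-methylbut-3-enoic acid
Product: 3 geranyl 3-methylbut-3-enoate
Conditions: DCC, DMAP (cat.), CH2Cl2, 0 °C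
Reagents that add atoms: none
Why: Steglich esterification of an unhindered primary allylic alcohol, run cold and briefly so that the β,γ-double bond of the acyl part does not move (the conjugated isomer would give the same dienolate in step 2).

Step 2
Reactants: 3 geranyl 3-methylbut-3-enoate
Product: 5 (2S,3S)-3-ethenyl-3,7-dimethyl-2-(prop-1-en-2-yl)oct-6-enoic acid, via boron ketene acetal 4 (not isolated)
Conditions: (R,R)-2-bromo-4,5-diphenyl-1,3-bis{[3,5-bis(trifluoromethyl)phenyl]sulfonyl}-1,3,2-diazaborolidine, Et3N, toluene–hexane, −78 → −20 °C; aq. work-up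
Reagents that add atoms: none
Why: Enantioselective boron-mediated Ireland–Claisen rearrangement, in which the ketene acetal (O–B trans to the isopropenyl group) and the (E)-alkene of the geranyl part pass through a chair transition state that sets C5 and quaternary C10 in the required relative sense (C4 anti to C9), while the C2-symmetric controller on boron selects the enolate face and thus the absolute configuration.

Step 3
Reactants: 5 (2S,3S)-3-ethenyl-3,7-dimethyl-2-(prop-1-en-2-yl)oct-6-enoic acid
Product: 6 (2S,3S)-3-ethenyl-3,7-dimethyl-2-(prop-1-en-2-yl)oct-6-en-1-ol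
Conditions: LiAlH4, Et2O, 0 °C → rt
Reagents that add atoms: none
Why: Hydride reduction of a carboxylic acid to the primary alcohol, which leaves the three isolated alkenes and both stereocentres untouched.

Step 4
Reactants: 6 (2S,3S)-3-ethenyl-3,7-dimethyl-2-(prop-1-en-2-yl)oct-6-en-1-ol
Product: 7 (2S,3S)-3-ethenyl-3,7-dimethyl-2-(prop-1-en-2-yl)oct-6-enal
Conditions: Dess–Martin periodinane, NaHCO3, CH2Cl2, 0 °C
Reagents that add atoms: none
Why: Dess–Martin oxidation under buffered, non-basic conditions should give the α-branched β,γ-unsaturated aldehyde without epimerisation at C5 or conjugation of the isopropenyl group.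

Step 5
Reactants: 7 (2S,3S)-3-ethenyl-3,7-dimethyl-2-(prop-1-en-2-yl)oct-6-enal
Product: 8 (1S,2S,3S,6S)-3-ethenyl-3-methyl-2,6-di(prop-1-en-2-yl)cyclohexan-1-ol (6α-hydroxy-β-elemene)
Conditions: ZnBr2 (cat.), CH2Cl2, 0 °C
Reagents that add atoms: none
Why: Intramolecular carbonyl-ene reaction of the citronellal-to-isopulegol kind, whose chair transition state (C5 isopropenyl, forming C6–O and C7 substituent equatorial, C10 methyl axial) closes ring B and sets C6 (α-OH) and C7 (β-isopropenyl) trans to each other and in the required relation to C5.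

Step 6
Reactants: 9 methyl 2-(hydroxymethyl)acrylate
Product: 10 methyl 2-{[(tert-butyldimethylsilyl)oxy]methyl}acrylate
Conditions: TBSCl, imidazole, CH2Cl2, 0 °C → rt
Reagents that add atoms: tert-butyldimethylsilyl chloride, CC(C)(C)[Si](C)(C)Cl
Why: Standard silylation of a primary allylic alcohol, which masks the hydroxyl group of the future side chain against acylation and against MnO2.

Step 7
Reactants: 10 methyl 2-{[(tert-butyldimethylsilyl)oxy]methyl}acrylate
Product: 11 2-{[(tert-butyldimethylsilyl)oxy]methyl}acrylic acid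
Conditions: LiOH, THF–H2O, 0 °C → rt; then dilute HCl to pH 4
Reagents that add atoms: lithium hydroxide, [Li+].[OH-]
Why: Saponification of an unhindered methyl ester, in which the α-substituent slows conjugate addition of hydroxide and the TBS ether survives the mild base.

Step 8
Reactants: 8 6α-hydroxy-β-elemene; 11 2-{[(tert-butyldimethylsilyl)oxy]methyl}acrylic acid
Product: 13 6α-(TBS-acryloyloxy)-β-elemene, via mixed anhydride 12 (not isolated)
Conditions: 2,4,6-trichlorobenzoyl chloride, Et3N, toluene, rt; then 8, DMAP, 40 °C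
Reagents that add atoms: none
Why: Yamaguchi esterification, chosen because the equatorial C6 hydroxyl group is flanked by two isopropenyl groups; the ester also blocks lactol formation with the formyl groups made in step 9.

Step 9
Reactants: 13 6α-(TBS-acryloyloxy)-β-elemene
Product: 14 6α-(TBS-acryloyloxy)elema-1,4(15),11(13)-triene-3,12-dial
Conditions: SeO2, 1,4-dioxane, 70 °C
Reagents that add atoms: selenium dioxide, O=[Se]=O
Why: Two-directional Riley allylic oxidation (ene reaction, then 2,3-sigmatropic shift) of both isopropenyl methyl groups to 2-substituted acroleins; the vinyl group has no allylic hydrogen and the acrylate alkene is too electron-poor to react.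

Step 10
Reactants: 14 6α-(TBS-acryloyloxy)elema-1,4(15),11(13)-triene-3,12-dial
Product: 15 6α-(TBS-acryloyloxy)-1-oxoelema-4(15),11(13)-diene-3,12-dial (acetyl group on C10)
Conditions: PdCl2 (cat.), CuCl, O2 (1 atm), DMF–H2O, rt
Reagents that add atoms: water, O
Why: Wacker–Tsuji oxidation, in which divalent palladium binds only the monosubstituted, electron-neutral vinyl group (the other three alkenes are 1,1-disubstituted and conjugated to carbonyl groups) and Markovnikov attack of water gives the methyl ketone.

Step 11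
Reactants: 15 6α-(TBS-acryloyloxy)-1-oxoelema-4(15),11(13)-diene-3,12-dial
Product: 18 6α-(TBS-acryloyloxy)-3α-hydroxy-1-oxoeudesma-4(15),11(13)-dien-12-al, via enol silane 16 (not isolated), via silyl ether 17 (not isolated)
Conditions: TMSOTf, iPr2NEt, CH2Cl2 (high dilution), −78 → −30 °C; then aq. citric acid, THF, 0 °C
Reagents that add atoms: none
Why: iPr2NEt and TMSOTf convert the only enolisable carbonyl group, the acetyl group on quaternary C10, into enol silane 16 (both formyl groups and both acrylate-type esters lack α-hydrogen), and TMSOTf then activates the C3 formyl group so that C2 adds to C3 through an open transition state with silyl transfer to give 17, which the acidic work-up desilylates. The closest known reaction type is the one-pot silyl triflate/amine enol silane formation–Mukaiyama aldol addition of methyl ketones to non-enolisable aldehydes, used here intramolecularly. Ring A is closed in the 6-(enolendo)-exo-trig mode by the C2–C3 bond on the chair of ring B, whose C5 and C10 side arms are both equatorial and therefore within bonding distance; no other ring is formed. The one new stereocentre, C3, is controlled by the s-trans conformation of the silyl-activated 2-substituted enal inside the chair-like transition state, which turns the oxygen to the axial α side (3α); this hydroxyl group directs step 13 and the centre is then set to 3β in step 14. The step needs 1,2-addition at C3 instead of 1,4-addition at C15, which would also close a six-membered ring, and kinetic control with a hard, oxygen-bound silyl Lewis acid at low temperature secures this. It also needs the C3 formyl group to react before the C12 one, which ring size secures (six against eight members), and high dilution suppresses intermolecular aldol addition.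

Step 12
Reactants: 18 6α-(TBS-acryloyloxy)-3α-hydroxy-1-oxoeudesma-4(15),11(13)-dien-12-al
Product: 20 methyl 6α-(TBS-acryloyloxy)-3α-hydroxy-1-oxoeudesma-4(15),11(13)-dien-12-oate, via acrylic acid 19 (not isolated)
Conditions: NaClO2, NaH2PO4, 2-methylbut-2-ene, t-BuOH–H2O, 0 °C; crude acid: TMSCHN2, toluene–MeOH, 0 °C
Reagents that add atoms: sodium chlorite, [Na+].[O-]Cl=O; (trimethylsilyl)diazomethane, C[Si](C)(C)C=[N+]=[N-]
Why: Pinnick oxidation of the remaining enal in a weakly acidic buffer, which avoids retro-aldol cleavage and dehydration of the β-hydroxy ketone, followed by neutral methylation of the crude acid.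

Step 13
Reactants: 20 methyl 6α-(TBS-acryloyloxy)-3α-hydroxy-1-oxoeudesma-4(15),11(13)-dien-12-oate
Product: 21 methyl 6α-(TBS-acryloyloxy)-1β,3α-dihydroxyeudesma-4(15),11(13)-dien-12-oate
Conditions: Me4NBH(OAc)3, MeCN–AcOH, −30 °C
Reagents that add atoms: none
Why: Evans–Saksena hydroxyl-directed reduction, in which the axial 3α-hydroxyl group binds boron and delivers hydride to the α face of the C1 ketone to give the equatorial 1β-alcohol, while esters and acrylates are inert to this reagent.

Step 14
Reactants: 21 methyl 6α-(TBS-acryloyloxy)-1β,3α-dihydroxyeudesma-4(15),11(13)-dien-12-oate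
Product: 23 methyl 6α-(TBS-acryloyloxy)-1β,3β-dihydroxyeudesma-4(15),11(13)-dien-12-oate, via enone 22 (not isolated)
Conditions: MnO2, CH2Cl2, rt; filtration, solvent change; CeCl3·7H2O, NaBH4, MeOH, −78 °C
Reagents that add atoms: none
Why: MnO2 oxidises only the allylic C3 carbinol (C1–OH is not allylic and the side-chain alcohol is silylated), and Luche 1,2-reduction of the sensitive 4(15)-en-3-one by axial attack from the α face, opposite the axial C10 methyl group, gives the equatorial 3β-alcohol.

Step 15
Reactants: 23 methyl 6α-(TBS-acryloyloxy)-1β,3β-dihydroxyeudesma-4(15),11(13)-dien-12-oate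
Product: 24 methyl 1β,3β-dihydroxy-6α-[2-(hydroxymethyl)acryloyloxy]eudesma-4(15),11(13)-dien-12-oate (target)
Conditions: HF·pyridine, pyridine, THF, 0 °C
Reagents that add atoms: none
Why: Buffered fluoride cleavage of the primary TBS ether, mild enough for both acrylate esters and the allylic alcohol.

Compound list
1 | geraniol | CC(C)=CCC/C(C)=C/CO | starting material
2 | 3-methylbut-3-enoic acid | CC(=C)CC(=O)O | starting material
3 | geranyl 3-methylbut-3-enoate | CC(=C)CC(=O)OC/C=C(\C)CCC=C(C)C | intermediate
4 | boron ketene acetal of 3 (O–B trans to isopropenyl, (R,R)-diazaborolidine on boron) | CC(=C)/C=C(/OB1N(S(=O)(=O)c2cc(cc(c2)C(F)(F)F)C(F)(F)F)[C@H](c2ccccc2)[C@@H](c2ccccc2)N1S(=O)(=O)c1cc(cc(c1)C(F)(F)F)C(F)(F)F)OC/C=C(\C)CCC=C(C)C | intermediate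
5 | (2S,3S)-3-ethenyl-3,7-dimethyl-2-(prop-1-en-2-yl)oct-6-enoic acid | OC(=O)[C@@H](C(C)=C)[C@](C)(C=C)CCC=C(C)C | intermediate
6 | (2S,3S)-3-ethenyl-3,7-dimethyl-2-(prop-1-en-2-yl)oct-6-en-1-ol | OC[C@@H](C(C)=C)[C@](C)(C=C)CCC=C(C)C | intermediate
7 | (2S,3S)-3-ethenyl-3,7-dimethyl-2-(prop-1-en-2-yl)oct-6-enal | O=C[C@@H](C(C)=C)[C@](C)(C=C)CCC=C(C)C | intermediate
8 | (1S,2S,3S,6S)-3-ethenyl-3-methyl-2,6-di(prop-1-en-2-yl)cyclohexan-1-ol (6α-hydroxy-β-elemene) | O[C@@H]1[C@@H](C(C)=C)[C@](C)(C=C)CC[C@H]1C(C)=C | intermediate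
9 | methyl 2-(hydroxymethyl)acrylate | C=C(CO)C(=O)OC | starting material
10 | methyl 2-{[(tert-butyldimethylsilyl)oxy]methyl}acrylate | C=C(CO[Si](C)(C)C(C)(C)C)C(=O)OC | intermediate
11 | 2-{[(tert-butyldimethylsilyl)oxy]methyl}acrylic acid | C=C(CO[Si](C)(C)C(C)(C)C)C(=O)O | intermediate
12 | mixed anhydride of 11 with 2,4,6-trichlorobenzoic acid | C=C(CO[Si](C)(C)C(C)(C)C)C(=O)OC(=O)c1c(Cl)cc(Cl)cc1Cl | intermediate
13 | 6α-(TBS-acryloyloxy)-β-elemene | C=C(CO[Si](C)(C)C(C)(C)C)C(=O)O[C@@H]1[C@@H](C(C)=C)[C@](C)(C=C)CC[C@H]1C(C)=C | intermediate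
14 | 6α-(TBS-acryloyloxy)elema-1,4(15),11(13)-triene-3,12-dial | C=C(CO[Si](C)(C)C(C)(C)C)C(=O)O[C@@H]1[C@@H](C(=C)C=O)[C@](C)(C=C)CC[C@H]1C(=C)C=O | intermediate
15 | 6α-(TBS-acryloyloxy)-1-oxoelema-4(15),11(13)-diene-3,12-dial | C=C(CO[Si](C)(C)C(C)(C)C)C(=O)O[C@@H]1[C@@H](C(=C)C=O)[C@](C)(C(C)=O)CC[C@H]1C(=C)C=O | intermediate
16 | trimethylsilyl enol ether of 15 (C1(OTMS)=C2H2) | C=C(CO[Si](C)(C)C(C)(C)C)C(=O)O[C@@H]1[C@@H](C(=C)C=O)[C@](C)(C(=C)O[Si](C)(C)C)CC[C@H]1C(=C)C=O | intermediate
17 | 3α-trimethylsilyl ether of 18 | C=C(CO[Si](C)(C)C(C)(C)C)C(=O)O[C@@H]1[C@H]2C(=C)[C@H](O[Si](C)(C)C)CC(=O)[C@]2(C)CC[C@H]1C(=C)C=O | intermediate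
18 | 6α-(TBS-acryloyloxy)-3α-hydroxy-1-oxoeudesma-4(15),11(13)-dien-12-al (5αH, 7αH, 10β-methyl) | C=C(CO[Si](C)(C)C(C)(C)C)C(=O)O[C@@H]1[C@H]2C(=C)[C@H](O)CC(=O)[C@]2(C)CC[C@H]1C(=C)C=O | intermediate
19 | 6α-(TBS-acryloyloxy)-3α-hydroxy-1-oxoeudesma-4(15),11(13)-dien-12-oic acid | C=C(CO[Si](C)(C)C(C)(C)C)C(=O)O[C@@H]1[C@H]2C(=C)[C@H](O)CC(=O)[C@]2(C)CC[C@H]1C(=C)C(=O)O | intermediate
20 | methyl 6α-(TBS-acryloyloxy)-3α-hydroxy-1-oxoeudesma-4(15),11(13)-dien-12-oate | C=C(CO[Si](C)(C)C(C)(C)C)C(=O)O[C@@H]1[C@H]2C(=C)[C@H](O)CC(=O)[C@]2(C)CC[C@H]1C(=C)C(=O)OC | intermediate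
21 | methyl 6α-(TBS-acryloyloxy)-1β,3α-dihydroxyeudesma-4(15),11(13)-dien-12-oate | C=C(CO[Si](C)(C)C(C)(C)C)C(=O)O[C@@H]1[C@H]2C(=C)[C@H](O)C[C@@H](O)[C@]2(C)CC[C@H]1C(=C)C(=O)OC | intermediate
22 | methyl 6α-(TBS-acryloyloxy)-1β-hydroxy-3-oxoeudesma-4(15),11(13)-dien-12-oate | C=C(CO[Si](C)(C)C(C)(C)C)C(=O)O[C@@H]1[C@H]2C(=C)C(=O)C[C@@H](O)[C@]2(C)CC[C@H]1C(=C)C(=O)OC | intermediate
23 | methyl 6α-(TBS-acryloyloxy)-1β,3β-dihydroxyeudesma-4(15),11(13)-dien-12-oate | C=C(CO[Si](C)(C)C(C)(C)C)C(=O)O[C@@H]1[C@H]2C(=C)[C@@H](O)C[C@@H](O)[C@]2(C)CC[C@H]1C(=C)C(=O)OC | intermediate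
24 | methyl 1β,3β-dihydroxy-6α-[2-(hydroxymethyl)acryloyloxy]eudesma-4(15),11(13)-dien-12-oate (5αH, 7αH, 10β-methyl) | C=C(CO)C(=O)O[C@@H]1[C@H]2C(=C)[C@@H](O)C[C@@H](O)[C@]2(C)CC[C@H]1C(=C)C(=O)OC | target

Total step count: 15. Longest linear sequence: 13 steps (steps 1–5 and 8–15, from geraniol).

Steps most likely to fail

Step 11 (key step). The enol silane may add in the conjugate sense to C15, which also closes a six-membered ring. The aldol may also lose silanol or water to give a cross-conjugated dienone. The fallback sets out from 15. The enol silane is formed as before and quenched with NBS to give the α-bromoketone F1. CrCl2 (LiI cat., THF, rt) converts F1 into a chromium enolate, which under neutral conditions adds to aldehydes only in the 1,2-sense (chromium Reformatsky reaction). The route is rejoined at 18.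

Step 9. The double allylic oxidation may stop halfway. It may instead attack the tertiary allylic C5–H and C7–H bonds, or degrade the material at the temperature needed. The fallback sets out from 13. Ene-type chlorination with HOCl (Ca(OCl)2, solid CO2, CH2Cl2–H2O) gives the bis(allylic chloride) F2. Amine N-oxide oxidation of both primary chlorides (N-methylmorpholine N-oxide, MeCN) then leads back to 14.

Step 10. Hydroxypalladation of the vinyl group next to quaternary C10 may be slow, water may attack the terminal carbon, or divalent palladium may trigger side reactions. The fallback sets out from 14. Dimethyldioxirane epoxidises the only alkene not conjugated to a carbonyl group and gives the epoxide F3 (both C1 epimers serve). LiI/AcOH opens it at the unhindered terminal carbon to the iodohydrin F4, and Dess–Martin oxidation gives the α-iodoketone F5. NaI/AcOH followed by Na2S2O3 removes the iodine, and the route is rejoined at 15.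

Further compounds
F1 | step 11 | α-bromoketone of 15 (bromoacetyl group on C10) | C=C(CO[Si](C)(C)C(C)(C)C)C(=O)O[C@@H]1[C@@H](C(=C)C=O)[C@](C)(C(=O)CBr)CC[C@H]1C(=C)C=O
F2 | step 9 | 3,12-dichloro-6α-(TBS-acryloyloxy)elema-1,4(15),11(13)-triene | C=C(CO[Si](C)(C)C(C)(C)C)C(=O)O[C@@H]1[C@@H](C(=C)CCl)[C@](C)(C=C)CC[C@H]1C(=C)CCl
F3 | step 10 | 1,2-epoxide of 14 (C1 epimers) | C=C(CO[Si](C)(C)C(C)(C)C)C(=O)O[C@@H]1[C@@H](C(=C)C=O)[C@](C)(C2CO2)CC[C@H]1C(=C)C=O
F4 | step 10 | 1-hydroxy-2-iodo derivative of 14 (C1 epimers) | C=C(CO[Si](C)(C)C(C)(C)C)C(=O)O[C@@H]1[C@@H](C(=C)C=O)[C@](C)(C(O)CI)CC[C@H]1C(=C)C=O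
F5 | step 10 | α-iodoketone of 15 (iodoacetyl group on C10) | C=C(CO[Si](C)(C)C(C)(C)C)C(=O)O[C@@H]1[C@@H](C(=C)C=O)[C@](C)(C(=O)CI)CC[C@H]1C(=C)C=O
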